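To the colleague who expects green and ochre to end level on the plateau: the plateau of the elm run is not flat, and its slope is the quick number wanted here.

| flask | Q | X | G | temperature | remark | time |
|---|---|---|---|---|---|---|
| alder | 2 M | 1.6 M | 56 mM | 85 °C | run made earlier |  |
| elm | 2 M | 1.6 M | 88 mM | 100 °C | run made earlier |  |
| green | 2.0 M | 1.60 M | 40 mM | 100 °C |  | 2.5 d |
| ochre | 2.0 M | 1.60 M | 40 mM | 100 °C |  | 8.0 d |

- alder (time / d: D / %, Q / %): 0.167: 7.2, 92.9; 0.500: 18.9, 80.9; 0.833: 28.7, 70.7; 1.25: 39.0, 60.8; 1.67: 47.1, 53.0; 2.50: 59.0, 40.8; 4.00: 62.6, 36.4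
- elm (time / h: D / %, Q / %): 2.00: 14.1, 85.8; 6.00: 34.2, 65.6; 10.0: 48.0, 52.0; 15.0: 58.5, 41.6; 20.0: 58.5, 40.1; 30.0: 59.8, 38.2; 40.0: 60.3, 38.2

(readings scatter by 0.3 percentage points)

1. the winner by amount of D, in percent of the Q charged; "neither" if no more than 2 percentage points parts them (green / ochre / neither)
2. how much D is there at the end, in percent of the Q charged: green
3. how much D is there at the end, in percent of the Q charged: ochre

- what was read earlier has a scatter of 0.3 percentage points, one standard deviation

Elm's D gains 10 percentage points in the 5.00 h up to 15.0 h, then 1.8 points in the following 25.0 h. Elm's Q still stands at 38.2% in the last reading, so the break in elm points to X as the limiting reagent. The tail time is the time elm's plateau needs to gain the margin of 2 points: read from elm, with the scatter of its readings, it is 1.16 d.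

Green and ochre share one charge and elm's temperature of 100 °C, and they differ in time. Assuming a rate proportional to the square root of G, green's break falls near 0.927 d, earlier than its reading at 2.5 d. The 5.50 d between the readings are then 4.75 tail times, which gives ochre a lead of 9.5 points, more than the margin. This reckoning commits to the winner and the gap, not to the height of the plateau.

The forecast chose neither, with green at 61.5% and ochre at 62.5%: “Green and ochre should finish nearly equal”. The flasks give green 55.2% and ochre 62.5%, so ochre wins by 7.3 points.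

    G → 2 E (k = 0.0770 h⁻¹, Ea = 120 kJ mol⁻¹)
    X + Z → D + E (k = 1.40 × 10⁷ L mol⁻¹ h⁻¹, Ea = 29.0 kJ mol⁻¹)
    Q + E → Z (k = 8.10 × 10⁵ L mol⁻¹ h⁻¹, Ea = 38.0 kJ mol⁻¹)
    X ⇌ J (K = 20.0, k = 0.0530 h⁻¹, Ea = 127 kJ mol⁻¹, ΔH = 16.0 kJ mol⁻¹)
    2 E → L (k = 2.00 × 10⁸ L mol⁻¹ s⁻¹, Ea = 15.0 kJ mol⁻¹)
    (constants at 100 °C)

That lead corresponds to a tail time of 1.50 d, longer than elm's 1.16 d. At 0.295 d, green uses X in the step to D 1.7 times as fast as in the forward step to J. Green at 2.50 d holds X at 0% and J at 0.495 M, and ochre at 8.00 d holds J at 0.349 M. For green read at 6.0 d, the extra time is 3.02 tail times, which gives 61.2%. The computed result is 60.2%.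

(The earlier runs and the new flask are simulated with made-up constants.)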